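**Retrosynthetic overview**
- Feature: the only ring is a 1,4-benzoquinone, numbered C1(=O), C2(OH), C3(C16H33), C4(=O), C5(OMe), C6(H). Its C1–C2–C3–C4 arc carries oxygen on C1, C2 and C4 and is the four-carbon skeleton of squaric acid; the C5(OMe)=C6H edge is a 1-methoxyvinyl unit.
- Endgame: the C2 hydroxyl comes from a C2 tert-butyl ether by acidolysis, which leaves the C5 methyl ether alone. The quinone comes from the C4-silylated hydroquinone by desilylation and Ag2O oxidation.
- Key disconnection: the C1–C6 bond. The arene arises from a 4-(1-methoxyvinyl)-4-silyloxycyclobutenone by 4π opening to a dienylketene and 6π closure.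
- Cyclobutenone: di-tert-butyl squarate takes CH2=C(OMe)Li first (C4–C5 bond) and the alkoxide is silylated. C16H33Li and a (CF3CO)2O-triggered 1,3-carbonyl transposition then place hexadecyl on C3, beside the carbinol carbon C4.
- Ring order: the four-membered ring is bought; the six-membered ring is made once, in step 3, at the expense of the four-membered ring.

Key step: step 3

Assumption: di-tert-butyl squarate, methyl vinyl ether (condensed from a cylinder) and 1-iodohexadecane are taken as purchasable, the iodide is chosen over the bromide because its exchange with t-BuLi is cleaner, and since the target has no stereocentre all chiral intermediates are carried racemic.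

**Step 1**
Reactants: 1 di-tert-butyl squarate; 2 methyl vinyl ether
Product: 5 2,3-di-tert-butoxy-4-(1-methoxyvinyl)-4-(trimethylsilyloxy)cyclobut-2-en-1-one (racemic), via 1-methoxyvinyllithium 3 (not isolated), via lithium alkoxide adduct 4 (not isolated)
Conditions: 2 (excess), t-BuLi, THF, −78 to 0 °C; cannulated into 1, THF, −78 °C; Me3SiCl, −78 to 0 °C; aq NaHCO3; Et3N-deactivated SiO2
Reagents that add atoms: chlorotrimethylsilane, C[Si](C)(C)Cl
Why: Alpha-lithiation of the enol ether and 1,2-addition of the resulting vinyllithium to one of the two equivalent squarate carbonyls should stop at the mono-adduct, because the remaining carbonyl is a vinylogous ester next to an alkoxide, and O-silylation of that alkoxide with Me3SiCl blocks the carbinol, whose stereocentre forms racemic and is erased in step 3.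

**Step 2**
Reactants: 5 2,3-di-tert-butoxy-4-(1-methoxyvinyl)-4-(trimethylsilyloxy)cyclobut-2-en-1-one; 6 1-iodohexadecane
Product: 10 2-tert-butoxy-3-hexadecyl-4-(1-methoxyvinyl)-4-(trimethylsilyloxy)cyclobut-2-en-1-one (racemic), via hexadecyllithium 7 (not isolated), via lithium cyclobutenol alkoxide 8 (not isolated), via allylic trifluoroacetate 9 (not isolated)
Conditions: 6, t-BuLi (2 equiv), pentane/Et2O, −78 °C, then briefly rt to destroy residual t-BuLi; added to 5, THF, −78 °C; 2,6-lutidine, (CF3CO)2O (slight excess), −78 °C; aq NaHCO3 at low temperature; Et3N-deactivated SiO2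
Reagents that add atoms: none
Why: Iodine–lithium exchange gives the primary alkyllithium, which adds 1,2 to the only carbonyl of 5 (either face, the new centre is lost again at once), and O-trifluoroacetylation followed by ionisation to a tert-butoxy-stabilised cyclobutenyl cation that sheds isobutene from its far terminus accomplishes the known 1,3-carbonyl transposition of protected squarate adducts, with 2,6-lutidine taking up the acid so that the enol ether and the silyl ether survive.

**Step 3**
Reactants: 10 2-tert-butoxy-3-hexadecyl-4-(1-methoxyvinyl)-4-(trimethylsilyloxy)cyclobut-2-en-1-one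
Product: 13 2-tert-butoxy-3-hexadecyl-5-methoxy-4-(trimethylsilyloxy)phenol, via dienylketene 11 (not isolated), via cyclohexa-2,4-dienone 12 (not isolated)
Conditions: degassed PhMe (dilute), 110 °C, Ar, base-washed glassware; concentrated and used crude
Reagents that add atoms: none
Why: Heating opens the strained cyclobutenone by a conrotatory 4π electrocyclic reaction (the C1–C4 bond breaks) to dienylketene 11, a disrotatory 6π electrocyclisation then joins the ketene carbon (quinone C1) to the unsubstituted vinyl CH2 carbon (C6), and enolisation of cyclohexadienone 12 aromatises the new ring. The closest known reaction type is the thermal ring expansion of squarate-derived 4-alkenyl-4-oxycyclobutenones to hydroquinones (Moore rearrangement), which includes alpha-alkoxyvinyl substrates. The one ring closed is the six-membered carbocycle, closed in the 6π electrocyclic mode with one new C–C bond, and relief of ring strain plus aromatisation make the sequence irreversible overall. No stereocentre is created and the racemic centre C4 of 10 is erased. The selectivity needed is torquoselectivity in the opening: the donor OSiMe3 group on C4 rotates outward, which turns the methoxyvinyl group inward and cis to the ketene, and a ketene of the other geometry can only re-close to 10. The substitution pattern needs no further control, since OtBu, hexadecyl, OSiMe3 and OMe already sit on C2, C3, C4 and C5 before the ring is opened.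

**Step 4**
Reactants: 13 2-tert-butoxy-3-hexadecyl-5-methoxy-4-(trimethylsilyloxy)phenol
Product: 15 2-tert-butoxy-3-hexadecyl-5-methoxy-1,4-benzoquinone, via hydroquinone 14 (not isolated)
Conditions: Bu4NF, AcOH, THF, 0 °C; then Ag2O (excess), rt; filtration through Celite
Reagents that add atoms: none
Why: Buffered fluoride desilylation of the aryl silyl ether frees the electron-rich hydroquinone, which Ag2O dehydrogenates to the 1,4-benzoquinone under neutral conditions (hydroquinone-to-quinone oxidation) that touch neither the tert-butyl nor the methyl ether.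

**Step 5**
Reactants: 15 2-tert-butoxy-3-hexadecyl-5-methoxy-1,4-benzoquinone
Product: 16 3-hexadecyl-2-hydroxy-5-methoxy-1,4-benzoquinone (target)
Conditions: CF3CO2H, CH2Cl2, 0 °C to rt
Reagents that add atoms: none
Why: Acidolysis of a tert-butyl ether (E1 loss of the tert-butyl cation as isobutene) is easy here because the C2 oxygen is part of a vinylogous ester, whereas the C5 methyl ether cannot ionise and finds no water to be hydrolysed by, so only the C2 hydroxyl is unveiled.

**Compound list**
1 | di-tert-butyl squarate (3,4-di-tert-butoxycyclobut-3-ene-1,2-dione) | CC(C)(C)OC1=C(OC(C)(C)C)C(=O)C1=O | starting material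
2 | methyl vinyl ether | COC=C | starting material
3 | 1-methoxyvinyllithium | [Li]C(=C)OC | intermediate
4 | lithium 2,3-di-tert-butoxy-1-(1-methoxyvinyl)-4-oxocyclobut-2-en-1-olate (racemic) | [Li]OC1(C(=C)OC)C(OC(C)(C)C)=C(OC(C)(C)C)C1=O | intermediate
5 | 2,3-di-tert-butoxy-4-(1-methoxyvinyl)-4-(trimethylsilyloxy)cyclobut-2-en-1-one (racemic) | C=C(OC)C1(O[Si](C)(C)C)C(OC(C)(C)C)=C(OC(C)(C)C)C1=O | intermediate
6 | 1-iodohexadecane | CCCCCCCCCCCCCCCCI | starting material
7 | hexadecyllithium | [Li]CCCCCCCCCCCCCCCC | intermediate
8 | lithium 2,3-di-tert-butoxy-1-hexadecyl-4-(1-methoxyvinyl)-4-(trimethylsilyloxy)cyclobut-2-en-1-olate (racemic, mixture of diastereomers) | CCCCCCCCCCCCCCCCC1(O[Li])C(OC(C)(C)C)=C(OC(C)(C)C)C1(O[Si](C)(C)C)C(=C)OC | intermediate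
9 | 2,3-di-tert-butoxy-1-hexadecyl-4-(1-methoxyvinyl)-4-(trimethylsilyloxy)cyclobut-2-en-1-yl trifluoroacetate (racemic, mixture of diastereomers) | CCCCCCCCCCCCCCCCC1(OC(=O)C(F)(F)F)C(OC(C)(C)C)=C(OC(C)(C)C)C1(O[Si](C)(C)C)C(=C)OC | intermediate
10 | 2-tert-butoxy-3-hexadecyl-4-(1-methoxyvinyl)-4-(trimethylsilyloxy)cyclobut-2-en-1-one (racemic) | CCCCCCCCCCCCCCCCC1=C(OC(C)(C)C)C(=O)C1(O[Si](C)(C)C)C(=C)OC | intermediate
11 | (3E)-2-tert-butoxy-3-hexadecyl-5-methoxy-4-(trimethylsilyloxy)hexa-1,3,5-trien-1-one | CCCCCCCCCCCCCCCC/C(C(OC(C)(C)C)=C=O)=C(\O[Si](C)(C)C)C(=C)OC | intermediate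
12 | 2-tert-butoxy-3-hexadecyl-5-methoxy-4-(trimethylsilyloxy)cyclohexa-2,4-dien-1-one | CCCCCCCCCCCCCCCCC1=C(OC(C)(C)C)C(=O)CC(OC)=C1O[Si](C)(C)C | intermediate
13 | 2-tert-butoxy-3-hexadecyl-5-methoxy-4-(trimethylsilyloxy)phenol | CCCCCCCCCCCCCCCCc1c(OC(C)(C)C)c(O)cc(OC)c1O[Si](C)(C)C | intermediate
14 | 2-tert-butoxy-3-hexadecyl-5-methoxybenzene-1,4-diol | CCCCCCCCCCCCCCCCc1c(OC(C)(C)C)c(O)cc(OC)c1O | intermediate
15 | 2-tert-butoxy-3-hexadecyl-5-methoxycyclohexa-2,5-diene-1,4-dione | CCCCCCCCCCCCCCCCC1=C(OC(C)(C)C)C(=O)C=C(OC)C1=O | intermediate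
16 | 3-hexadecyl-2-hydroxy-5-methoxycyclohexa-2,5-diene-1,4-dione | CCCCCCCCCCCCCCCCC1=C(O)C(=O)C=C(OC)C1=O | target

**Total step count:** 5
**Longest linear sequence:** 5 steps (1 → 5 → 10 → 13 → 15 → 16)

**Steps most likely to fail**

Step 3.
- Risk: isobutene, the silyl group or the enol ether may be lost, thermally or through trace acid, before the ring opens. The 6π closure may also be slowed because the neighbouring methoxy and silyloxy groups twist the triene out of plane, so that the ketene is consumed by dimerisation or by adventitious nucleophiles.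
- Fallback: the ring construction is given up and a bought arene is functionalised. The fallback sets out from 6.
- 1,2,4,5-Tetramethoxybenzene F1 is lithiated between two methoxy groups (n-BuLi, THF, 0 °C) to 2,3,5,6-tetramethoxyphenyllithium F2, which is alkylated with 6 to 3-hexadecyl-1,2,4,5-tetramethoxybenzene F3.
- Oxidative demethylation with (NH4)2Ce(NO3)6 in MeCN/H2O should give 3-hexadecyl-2,5-dimethoxy-1,4-benzoquinone F4.
- Aqueous NaOH followed by acid hydrolyses both vinylogous esters to 3-hexadecyl-2,5-dihydroxy-1,4-benzoquinone F5.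
- MeOH with catalytic H2SO4 (Fischer-type vinylogous esterification) should methylate the unhindered C5 hydroxyl in preference to the C2 hydroxyl flanked by the chain. The fallback comes back to the route at 16.

Step 2.
- Risk: the silyl group may migrate from oxygen to oxygen in the vicinal alkoxide. Excess anhydride or liberated acid may attack the enol ether. The methoxyvinyl group may undergo a semipinacol shift in the cyclobutenyl cation. The poorly soluble long-chain alkyllithium may add sluggishly.
- Fallback: the same substitution pattern is drawn from the innate regioselectivity of a cyclobutenedione, so no transposition is run in the presence of sensitive groups. The fallback sets out from 1, 2 and 7.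
- Compound 7 adds to 1 at −78 °C, and (CF3CO)2O collapses the adduct to 3-tert-butoxy-4-hexadecylcyclobut-3-ene-1,2-dione F6.
- Separately, 2 is brominated (Br2, CH2Cl2, −78 °C) to 1,2-dibromo-1-methoxyethane F7, which is dehydrobrominated with i-Pr2NEt to (Z)-1-bromo-2-methoxyethene F8.
- Bromine–lithium exchange (n-BuLi, Et2O, −78 °C) converts F8 with retention into (Z)-2-methoxyvinyllithium F9.
- F9 adds to the more electrophilic carbonyl of F6, the one next to the tert-butoxy carbon, which is not a vinylogous ester. This gives 3-tert-butoxy-2-hexadecyl-4-hydroxy-4-[(Z)-2-methoxyvinyl]cyclobut-2-en-1-one F10.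
- Heating F10 in toluene runs the same opening and closing sequence with the ring mapped the other way round: the ketene carbon becomes C4 and bonds to the CH(OMe) carbon, C5. The fallback comes back to the route at 14, which is oxidised with Ag2O as in step 4.

Step 1.
- Risk: silylation of the hindered tertiary lithium alkoxide may be incomplete, and the trimethylsilyl group may be lost or the enol ether hydrolysed during work-up and chromatography.
- Fallback: the carbinol oxygen is capped as a methyl ether that is taken off oxidatively at the end. The fallback sets out from 4.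
- Quenching 4 with CF3SO3Me gives 2,3-di-tert-butoxy-4-methoxy-4-(1-methoxyvinyl)cyclobut-2-en-1-one F11.
- Addition of 7 and the (CF3CO)2O/2,6-lutidine transposition give 2-tert-butoxy-3-hexadecyl-4-methoxy-4-(1-methoxyvinyl)cyclobut-2-en-1-one F12.
- Thermolysis in toluene, with the methoxy group rotating outward, gives 2-tert-butoxy-3-hexadecyl-4,5-dimethoxyphenol F13.
- Oxidative demethylation of this 4-methoxyphenol with (NH4)2Ce(NO3)6 in MeCN/H2O at 0 °C comes back to the route at 15.

**Further compounds**
F1 | step 3 | 1,2,4,5-tetramethoxybenzene (purchased) | COc1cc(OC)c(OC)cc1OC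
F2 | step 3 | 2,3,5,6-tetramethoxyphenyllithium | [Li]c1c(OC)c(OC)cc(OC)c1OC
F3 | step 3 | 3-hexadecyl-1,2,4,5-tetramethoxybenzene | CCCCCCCCCCCCCCCCc1c(OC)c(OC)cc(OC)c1OC
F4 | step 3 | 3-hexadecyl-2,5-dimethoxy-1,4-benzoquinone | CCCCCCCCCCCCCCCCC1=C(OC)C(=O)C=C(OC)C1=O
F5 | step 3 | 3-hexadecyl-2,5-dihydroxy-1,4-benzoquinone | CCCCCCCCCCCCCCCCC1=C(O)C(=O)C=C(O)C1=O
F6 | step 2 | 3-tert-butoxy-4-hexadecylcyclobut-3-ene-1,2-dione | CCCCCCCCCCCCCCCCC1=C(OC(C)(C)C)C(=O)C1=O
F7 | step 2 | 1,2-dibromo-1-methoxyethane (racemic) | COC(Br)CBr
F8 | step 2 | (Z)-1-bromo-2-methoxyethene | CO/C=C\Br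
F9 | step 2 | (Z)-2-methoxyvinyllithium | CO/C=C\[Li]
F10 | step 2 | 3-tert-butoxy-2-hexadecyl-4-hydroxy-4-[(Z)-2-methoxyvinyl]cyclobut-2-en-1-one (racemic) | CCCCCCCCCCCCCCCCC1=C(OC(C)(C)C)C(O)(/C=C\OC)C1=O
F11 | step 1 | 2,3-di-tert-butoxy-4-methoxy-4-(1-methoxyvinyl)cyclobut-2-en-1-one (racemic) | C=C(OC)C1(OC)C(OC(C)(C)C)=C(OC(C)(C)C)C1=O
F12 | step 1 | 2-tert-butoxy-3-hexadecyl-4-methoxy-4-(1-methoxyvinyl)cyclobut-2-en-1-one (racemic) | CCCCCCCCCCCCCCCCC1=C(OC(C)(C)C)C(=O)C1(OC)C(=C)OC
F13 | step 1 | 2-tert-butoxy-3-hexadecyl-4,5-dimethoxyphenol | CCCCCCCCCCCCCCCCc1c(OC(C)(C)C)c(O)cc(OC)c1OC
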